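## Retrosynthetic overview

1. Target 23 ⇒ diimide reduction of two olefination seams: C8=C9 (Wittig) and C11=C12 (Julia–Kocienski). This gives aldehyde 8 (C1–C8, finished 1,2-dioxane), the C9–C11 linchpin 16 (from (R)-3-bromo-2-methylpropan-1-ol, carries C10) and aldehyde 13 (C12–C18, masked tertiary hydroperoxide).
2. 1,2-Dioxane of 8 ⇒ new catalytic asymmetric 6-exo peroxy-Michael cyclisation of hydroperoxy enoate 6 (sets C3 and C2).
3. Both tertiary C–OO centres (C6 and C14) ⇒ stereoinvertive perhydrolysis of the 2,2-disubstituted oxetanes 5 and 10, both made by cross-metathesis from one oxetane 3.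
4. Oxetane 3 ⇒ hex-5-en-2-one by catalytic asymmetric Corey–Chaykovsky epoxidation and, in the same pot, ring expansion of the epoxide to the oxetane (key step).
5. Ring order: oxirane 2 (transient) → oxetane 3 (ring expansion; reopened in steps 3 and 7) → 1,2-dioxane (step 4), the only ring of the target.

Locants used below: C1 ester carbonyl, C2 (CHMe), C3 (ring CH), C4, C5, C6 (ring quaternary C), C7–C9, C10 (CHMe), C11–C13, C14 (C–OOH), C15, C16, C17=C18.

Assumption: triphenylphosphine, 1-phenyl-1H-tetrazole-5-thiol, 2-methoxypropene and the small reagents named on the "Reagents that add atoms" lines carry no compound number; the (R)-binaphtholate antipode of the lanthanum catalyst is taken as the one that adds CH2 to the Si face of 1 (otherwise the (S)-antipode is used).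

## Route

Step 1
Reactants: 1 hex-5-en-2-one
Product: 3 (2R)-2-(but-3-en-1-yl)-2-methyloxetane, via epoxide 2 (not isolated)
Conditions: Me3S(O)I/NaH (2.2 equiv ylide in two portions), LaLi3[(R)-binaphtholate]3 (5 then 15 mol %), (2,4,6-(MeO)3C6H2)3P=O, MS 5 Å, THF, rt then 45 °C
Reagents that add atoms: trimethylsulfoxonium iodide, C[S+](C)(C)=O.[I-]
Why: Catalytic asymmetric Corey–Chaykovsky epoxidation of the methyl ketone (methylene delivered to the Si face sets the quaternary centre as R) is followed in the same pot by ring expansion of the epoxide with a second ylide equivalent (SN2 at the CH2 terminus, then 4-exo-tet closure with loss of DMSO), which leaves the stereocentre untouched and raises the ee because the catalyst expands the major epoxide enantiomer faster.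

Step 2
Reactants: 3 (2R)-2-(but-3-en-1-yl)-2-methyloxetane; 4 methyl 2-methylprop-2-enoate (methyl methacrylate)
Product: 5 methyl (2E)-2-methyl-5-[(2R)-2-methyloxetan-2-yl]pent-2-enoate
Conditions: second-generation Hoveyda–Grubbs catalyst RuCl2(=CH-C6H4-2-OiPr)(H2IMes) (3 mol %), 4 (10 equiv), CH2Cl2, 40 °C
Reagents that add atoms: none
Why: Olefin cross-metathesis of the terminal alkene with excess methacrylate gives the E-trisubstituted enoate (ethene lost), and the oxetane and its stereocentre are inert to the ruthenium carbene.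

Step 3
Reactants: 5 methyl (2E)-2-methyl-5-[(2R)-2-methyloxetan-2-yl]pent-2-enoate
Product: 6 methyl (2E,6S)-6-hydroperoxy-8-hydroxy-2,6-dimethyloct-2-enoate
Conditions: H2O2 (anhydrous, in Et2O, 10 equiv), MoO2(acac)2 (5 mol %), Et2O, 0 °C → rt
Reagents that add atoms: hydrogen peroxide, OO
Why: Molybdenum-catalysed perhydrolysis of a 2,2-disubstituted oxetane, in which H2O2 attacks the activated tertiary C–O carbon from the rear (borderline SN2, inversion), so the (R)-oxetane gives the tertiary hydroperoxide with the C6 arrangement of the target (6S here and 6R in the target differ only through CIP priorities) and frees C8–OH, while the electron-poor enoate is untouched.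

Step 4
Reactants: 6 methyl (2E,6S)-6-hydroperoxy-8-hydroxy-2,6-dimethyloct-2-enoate
Product: 7 methyl (2R)-2-[(3S,6S)-6-(2-hydroxyethyl)-6-methyl-1,2-dioxan-3-yl]propanoate
Conditions: bifunctional iminophosphorane catalyst 3,5-(CF3)2C6H3NHC(S)NH–CH(tBu)CH2–N=P(C6H4-4-OMe)3 (tert-leucine-derived, 10 mol %), toluene, −20 °C
Reagents that add atoms: none
Why: Proposed new method: the superbasic iminophosphorane deprotonates the tertiary hydroperoxide (pKa about 13) to a chiral iminophosphonium peroxide ion pair while the thiourea binds the enoate carbonyl, so the peroxy oxygen closes 6-exo-trig onto the Si face of C3 (sets 3S) and the ester enolate is protonated inside the same ion pair on the Si face of C2 (sets 2R) faster than it can attack the O–O bond, the remote and nearly unbiased C6 centre (methyl versus 2-hydroxyethyl) not opposing the catalyst (antipode chosen accordingly); the closest known reaction types are the bifunctional iminophosphorane-catalysed enantioselective intramolecular oxa-Michael addition of alcohols to unsaturated esters, the enantioselective protonation in iminophosphorane-catalysed sulfa-Michael additions to α-substituted acrylates, and the non-selective amine-promoted intramolecular peroxy-Michael cyclisation.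

Step 5
Reactants: 7 methyl (2R)-2-[(3S,6S)-6-(2-hydroxyethyl)-6-methyl-1,2-dioxan-3-yl]propanoate
Product: 8 methyl (2R)-2-[(3S,6S)-6-methyl-6-(2-oxoethyl)-1,2-dioxan-3-yl]propanoate
Conditions: Dess–Martin periodinane, CH2Cl2, 0 °C → rt
Reagents that add atoms: none
Why: Dess–Martin oxidation of the primary alcohol to the aldehyde under neutral conditions that leave the dialkyl peroxide, the ester and the C2 centre untouched.

Step 6
Reactants: 3 (2R)-2-(but-3-en-1-yl)-2-methyloxetane; 9 2-methylbut-2-ene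
Product: 10 (2R)-2-methyl-2-(4-methylpent-3-en-1-yl)oxetane
Conditions: second-generation Grubbs catalyst RuCl2(=CHPh)(PCy3)(H2IMes) (2 mol %), neat 9 (excess), 35 °C
Reagents that add atoms: none
Why: Olefin cross-metathesis with excess 2-methylbut-2-ene exchanges =CH2 for =C(CH3)2 (propene lost), giving the 4-methylpent-3-enyl terminus without touching the oxetane stereocentre.

Step 7
Reactants: 10 (2R)-2-methyl-2-(4-methylpent-3-en-1-yl)oxetane
Product: 11 (3S)-3-hydroperoxy-3,7-dimethyloct-6-en-1-ol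
Conditions: H2O2 (anhydrous, in Et2O, 10 equiv), MoO2(acac)2 (5 mol %), Et2O, 0 °C
Reagents that add atoms: hydrogen peroxide, OO
Why: The same molybdenum-catalysed stereoinvertive oxetane perhydrolysis as in step 3 converts the (R)-oxetane into the tertiary hydroperoxide with the C14 arrangement of the target (3S here) and frees C12–OH, the reaction being kept at 0 °C and stopped at full conversion to spare the trisubstituted alkene.

Step 8
Reactants: 11 (3S)-3-hydroperoxy-3,7-dimethyloct-6-en-1-ol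
Product: 12 (3S)-3-[(2-methoxypropan-2-yl)peroxy]-3,7-dimethyloct-6-en-1-ol
Conditions: 2-methoxypropene (1.1 equiv), PPTS (2 mol %), CH2Cl2, −20 °C; brief MeOH quench
Reagents that add atoms: 2-methoxypropene, COC(C)=C
Why: Acid-catalysed addition of the hydroperoxide to the enol ether gives the 2-methoxyprop-2-yl monoperoxyketal, the more acidic α-effect OOH reacting faster than the primary OH, and any far more labile O-alkyl mixed ketal is methanolysed back in the quench.

Step 9
Reactants: 12 (3S)-3-[(2-methoxypropan-2-yl)peroxy]-3,7-dimethyloct-6-en-1-ol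
Product: 13 (3S)-3-[(2-methoxypropan-2-yl)peroxy]-3,7-dimethyloct-6-enal
Conditions: Dess–Martin periodinane, pyridine, CH2Cl2, 0 °C
Reagents that add atoms: none
Why: Pyridine-buffered Dess–Martin oxidation gives the aldehyde while preserving the acid-labile peroxyketal and the trisubstituted alkene.

Step 10
Reactants: 14 (2R)-3-bromo-2-methylpropan-1-ol
Product: 15 5-{[(2R)-3-bromo-2-methylpropyl]sulfanyl}-1-phenyl-1H-tetrazole
Conditions: 1-phenyl-1H-tetrazole-5-thiol, PPh3, DIAD, THF, 0 °C → rt
Reagents that add atoms: 1-phenyl-1H-tetrazole-5-thiol, Sc1nnnn1-c1ccccc1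
Why: Mitsunobu thioetherification of the primary alcohol places sulfur on the future C11 without involving the C10 stereocentre (chiral pool) or the primary bromide.

Step 11
Reactants: 15 5-{[(2R)-3-bromo-2-methylpropyl]sulfanyl}-1-phenyl-1H-tetrazole
Product: 16 [(2S)-2-methyl-3-[(1-phenyl-1H-tetrazol-5-yl)sulfanyl]propyl]triphenylphosphonium bromide
Conditions: PPh3 (1.5 equiv), MeCN, 85 °C (sealed)
Reagents that add atoms: triphenylphosphine, c1ccc(cc1)P(c1ccccc1)c1ccccc1
Why: SN2 quaternisation of triphenylphosphine by the primary bromide gives the Wittig salt at the future C9 (the descriptor changes to S only through CIP priorities).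

Step 12
Reactants: 16 [(2S)-2-methyl-3-[(1-phenyl-1H-tetrazol-5-yl)sulfanyl]propyl]triphenylphosphonium bromide; 8 methyl (2R)-2-[(3S,6S)-6-methyl-6-(2-oxoethyl)-1,2-dioxan-3-yl]propanoate
Product: 18 methyl (2R)-2-[(3S,6S)-6-methyl-6-[(2Z,4S)-4-methyl-5-[(1-phenyl-1H-tetrazol-5-yl)sulfanyl]pent-2-en-1-yl]-1,2-dioxan-3-yl]propanoate, via ylide 17 (not isolated)
Conditions: NaN(SiMe3)2 (1.0 equiv), THF, −78 °C; then 8, −78 → 0 °C
Reagents that add atoms: none
Why: Wittig olefination with the non-stabilised ylide forms C8=C9 (Z, geometry irrelevant since it is reduced in step 15), the aldehyde reacting far faster than the ester or the hindered dialkyl peroxide.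

Step 13
Reactants: 18 methyl (2R)-2-[(3S,6S)-6-methyl-6-[(2Z,4S)-4-methyl-5-[(1-phenyl-1H-tetrazol-5-yl)sulfanyl]pent-2-en-1-yl]-1,2-dioxan-3-yl]propanoate
Product: 19 methyl (2R)-2-[(3S,6S)-6-methyl-6-[(2Z,4S)-4-methyl-5-[(1-phenyl-1H-tetrazol-5-yl)sulfonyl]pent-2-en-1-yl]-1,2-dioxan-3-yl]propanoate
Conditions: H2O2 (30 % aq, 5 equiv), (NH4)6Mo7O24·4H2O (10 mol %), EtOH, 0 °C → rt
Reagents that add atoms: hydrogen peroxide, OO
Why: Molybdate-catalysed oxidation of the sulfide to the sulfone is chemoselective over the isolated Z-alkene, and the 1,2-dioxane and ester are inert.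

Step 14
Reactants: 19 methyl (2R)-2-[(3S,6S)-6-methyl-6-[(2Z,4S)-4-methyl-5-[(1-phenyl-1H-tetrazol-5-yl)sulfonyl]pent-2-en-1-yl]-1,2-dioxan-3-yl]propanoate; 13 (3S)-3-[(2-methoxypropan-2-yl)peroxy]-3,7-dimethyloct-6-enal
Product: 21 methyl (2R)-2-[(3S,6S)-6-[(2Z,4S,5E,8S)-8-[(2-methoxypropan-2-yl)peroxy]-4,8,12-trimethyltrideca-2,5,11-trien-1-yl]-6-methyl-1,2-dioxan-3-yl]propanoate, via sulfonyl carbanion 20 (not isolated)
Conditions: KN(SiMe3)2 (1.05 equiv), DME, −78 °C, 20 min; then 13, −78 °C → rt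
Reagents that add atoms: none
Why: Julia–Kocienski olefination (addition, Smiles rearrangement, loss of SO2 and tetrazololate) forms C11=C12 (mainly E, geometry irrelevant), and pre-forming the carbanion keeps free amide base away from the ester and the β-peroxy aldehyde so that C2, C10 and C14 are not disturbed.

Step 15
Reactants: 21 methyl (2R)-2-[(3S,6S)-6-[(2Z,4S,5E,8S)-8-[(2-methoxypropan-2-yl)peroxy]-4,8,12-trimethyltrideca-2,5,11-trien-1-yl]-6-methyl-1,2-dioxan-3-yl]propanoate
Product: 23 methyl (2R)-2-[(3S,6R)-6-[(4R,8R)-8-hydroperoxy-4,8,12-trimethyltridec-11-en-1-yl]-6-methyl-1,2-dioxan-3-yl]propanoate, via peroxyketal 22 (not isolated)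
Conditions: KO2CN=NCO2K (portionwise), AcOH, MeOH–CH2Cl2, 0 °C; then AcOH–H2O (4:1), rt; AgNO3–silica chromatography
Reagents that add atoms: none
Why: Diimide reduction transfers H2 to the two 1,2-disubstituted alkenes roughly ten to twenty times faster than to the trisubstituted C17=C18 alkene and does not cleave O–O bonds or touch any stereocentre, and aqueous acetic acid then hydrolyses the 2-methoxyprop-2-yl peroxyketal to the free hydroperoxide, over- and under-reduced material being removed on silver nitrate-impregnated silica.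

## Compound list

1 | hex-5-en-2-one | CC(=O)CCC=C | starting material
2 | (2R)-2-(but-3-en-1-yl)-2-methyloxirane | C=CCC[C@]1(C)CO1 | intermediate
3 | (2R)-2-(but-3-en-1-yl)-2-methyloxetane | C=CCC[C@]1(C)CCO1 | intermediate
4 | methyl 2-methylprop-2-enoate (methyl methacrylate) | COC(=O)C(C)=C | starting material
5 | methyl (2E)-2-methyl-5-[(2R)-2-methyloxetan-2-yl]pent-2-enoate | COC(=O)/C(C)=C/CC[C@]1(C)CCO1 | intermediate
6 | methyl (2E,6S)-6-hydroperoxy-8-hydroxy-2,6-dimethyloct-2-enoate | COC(=O)/C(C)=C/CC[C@@](C)(CCO)OO | intermediate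
7 | methyl (2R)-2-[(3S,6S)-6-(2-hydroxyethyl)-6-methyl-1,2-dioxan-3-yl]propanoate | COC(=O)[C@H](C)[C@@H]1CC[C@@](C)(CCO)OO1 | intermediate
8 | methyl (2R)-2-[(3S,6S)-6-methyl-6-(2-oxoethyl)-1,2-dioxan-3-yl]propanoate | COC(=O)[C@H](C)[C@@H]1CC[C@@](C)(CC=O)OO1 | intermediate
9 | 2-methylbut-2-ene | CC=C(C)C | starting material
10 | (2R)-2-methyl-2-(4-methylpent-3-en-1-yl)oxetane | CC(C)=CCC[C@]1(C)CCO1 | intermediate
11 | (3S)-3-hydroperoxy-3,7-dimethyloct-6-en-1-ol | CC(C)=CCC[C@@](C)(CCO)OO | intermediate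
12 | (3S)-3-[(2-methoxypropan-2-yl)peroxy]-3,7-dimethyloct-6-en-1-ol | CC(C)=CCC[C@@](C)(CCO)OOC(C)(C)OC | intermediate
13 | (3S)-3-[(2-methoxypropan-2-yl)peroxy]-3,7-dimethyloct-6-enal | CC(C)=CCC[C@@](C)(CC=O)OOC(C)(C)OC | intermediate
14 | (2R)-3-bromo-2-methylpropan-1-ol | BrC[C@H](C)CO | starting material
15 | 5-{[(2R)-3-bromo-2-methylpropyl]sulfanyl}-1-phenyl-1H-tetrazole | BrC[C@H](C)CSc1nnnn1-c1ccccc1 | intermediate
16 | [(2S)-2-methyl-3-[(1-phenyl-1H-tetrazol-5-yl)sulfanyl]propyl]triphenylphosphonium bromide | c1ccccc1[P+](c1ccccc1)(c1ccccc1)C[C@H](C)CSc1nnnn1-c1ccccc1.[Br-] | intermediate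
17 | triphenyl{(2S)-2-methyl-3-[(1-phenyl-1H-tetrazol-5-yl)sulfanyl]propylidene}phosphorane | c1ccccc1P(c1ccccc1)(c1ccccc1)=C[C@H](C)CSc1nnnn1-c1ccccc1 | intermediate
18 | methyl (2R)-2-[(3S,6S)-6-methyl-6-[(2Z,4S)-4-methyl-5-[(1-phenyl-1H-tetrazol-5-yl)sulfanyl]pent-2-en-1-yl]-1,2-dioxan-3-yl]propanoate | COC(=O)[C@H](C)[C@@H]1CC[C@@](C)(C/C=C\[C@H](C)CSc2nnnn2-c2ccccc2)OO1 | intermediate
19 | methyl (2R)-2-[(3S,6S)-6-methyl-6-[(2Z,4S)-4-methyl-5-[(1-phenyl-1H-tetrazol-5-yl)sulfonyl]pent-2-en-1-yl]-1,2-dioxan-3-yl]propanoate | COC(=O)[C@H](C)[C@@H]1CC[C@@](C)(C/C=C\[C@H](C)CS(=O)(=O)c2nnnn2-c2ccccc2)OO1 | intermediate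
20 | potassium salt of the α-sulfonyl carbanion of 19 | COC(=O)[C@H](C)[C@@H]1CC[C@@](C)(C/C=C\[C@H](C)[CH-]S(=O)(=O)c2nnnn2-c2ccccc2)OO1.[K+] | intermediate
21 | methyl (2R)-2-[(3S,6S)-6-[(2Z,4S,5E,8S)-8-[(2-methoxypropan-2-yl)peroxy]-4,8,12-trimethyltrideca-2,5,11-trien-1-yl]-6-methyl-1,2-dioxan-3-yl]propanoate | COC(=O)[C@H](C)[C@@H]1CC[C@@](C)(C/C=C\[C@H](C)/C=C/C[C@](C)(CCC=C(C)C)OOC(C)(C)OC)OO1 | intermediate
22 | methyl (2R)-2-[(3S,6R)-6-[(4S,8R)-8-[(2-methoxypropan-2-yl)peroxy]-4,8,12-trimethyltridec-11-en-1-yl]-6-methyl-1,2-dioxan-3-yl]propanoate | COC(=O)[C@H](C)[C@@H]1CC[C@@](C)(CCC[C@H](C)CCC[C@](C)(CCC=C(C)C)OOC(C)(C)OC)OO1 | intermediate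
23 | methyl (2R)-2-[(3S,6R)-6-[(4R,8R)-8-hydroperoxy-4,8,12-trimethyltridec-11-en-1-yl]-6-methyl-1,2-dioxan-3-yl]propanoate | COC(=O)[C@H](C)[C@@H]1CC[C@@](C)(CCC[C@H](C)CCC[C@](C)(CCC=C(C)C)OO)OO1 | target

## Step count and risks

Total: 15 steps. Longest linear sequence: 9 steps (1, 2, 3, 4, 5, 12, 13, 14, 15).

Risk 1, step 4 (the new reaction). The hydroperoxide may degrade the iminophosphorane (P–N cleavage), the enolate may close onto the O–O bond to give an epoxy ester, and the C2 protonation may be poorly selective. The fallback uses known peroxycarbenium chemistry, sets out from 3 and comes back at 7. Ozonolysis of 3 (O3, CH2Cl2, −78 °C; Me2S) gives 3-[(2R)-2-methyloxetan-2-yl]propanal F1. Perhydrolysis as in step 3 opens the oxetane with inversion, and the hydroperoxide closes onto the aldehyde to the peroxy-lactol (6S)-6-(2-hydroxyethyl)-6-methyl-1,2-dioxan-3-ol F2. Acetylation (Ac2O, pyridine, DMAP) gives (6S)-6-[2-(acetyloxy)ethyl]-6-methyl-1,2-dioxan-3-yl acetate F3. Me3SiOTf-mediated Mukaiyama-type addition of (E)-1-methoxy-1-(trimethylsilyloxy)prop-1-ene to the derived peroxycarbenium ion gives methyl (2R)-2-[(3S,6S)-6-[2-(acetyloxy)ethyl]-6-methyl-1,2-dioxan-3-yl]propanoate F4. This addition is not controlled at C3 or C2, so F4 has to be separated from its isomers by HPLC. K2CO3 in MeOH then removes the acetate to give 7.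

Risk 2, step 7. The molybdenum peroxo species, or the product hydroperoxide with molybdenum, may epoxidise the electron-rich trisubstituted alkene, and the alkene may take part in the ionising oxetane. The fallback installs the trisubstituted alkene after the peroxide; it sets out from 3 and comes back at 12. Perhydrolysis of 3 under the step 3 conditions (only a terminal alkene is present) gives (3S)-3-hydroperoxy-3-methylhept-6-en-1-ol F5. Perketalisation as in step 8 gives (3S)-3-[(2-methoxypropan-2-yl)peroxy]-3-methylhept-6-en-1-ol F6. Cross-metathesis of F6 with 9 (second-generation Grubbs catalyst RuCl2(=CHPh)(PCy3)(H2IMes)), which tolerates dialkyl peroxides, gives 12.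

Risk 3, step 15. Two disubstituted alkenes must be reduced fully beside the trisubstituted one, and the skipped diene of 21 is air-sensitive. The fallback reduces the alkenes one at a time; it sets out from 18 and comes back at 22. Diimide reduction of 18, where C8=C9 is the only alkene and can be driven to completion, gives methyl (2R)-2-[(3S,6R)-6-methyl-6-[(4S)-4-methyl-5-[(1-phenyl-1H-tetrazol-5-yl)sulfanyl]pentyl]-1,2-dioxan-3-yl]propanoate F7. Molybdate/H2O2 oxidation as in step 13 gives methyl (2R)-2-[(3S,6R)-6-methyl-6-[(4S)-4-methyl-5-[(1-phenyl-1H-tetrazol-5-yl)sulfonyl]pentyl]-1,2-dioxan-3-yl]propanoate F8. Julia–Kocienski olefination with 13 as in step 14 gives methyl (2R)-2-[(3S,6R)-6-[(4S,5E,8S)-8-[(2-methoxypropan-2-yl)peroxy]-4,8,12-trimethyltrideca-5,11-dien-1-yl]-6-methyl-1,2-dioxan-3-yl]propanoate F9. Only one disubstituted alkene then competes with the trisubstituted one in the final diimide reduction to 22, which is unmasked to 23 as in step 15.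

Further compounds
F1 | step 4 | 3-[(2R)-2-methyloxetan-2-yl]propanal | O=CCC[C@]1(C)CCO1
F2 | step 4 | (6S)-6-(2-hydroxyethyl)-6-methyl-1,2-dioxan-3-ol | OC1CC[C@@](C)(CCO)OO1
F3 | step 4 | (6S)-6-[2-(acetyloxy)ethyl]-6-methyl-1,2-dioxan-3-yl acetate | CC(=O)OC1CC[C@@](C)(CCOC(C)=O)OO1
F4 | step 4 | methyl (2R)-2-[(3S,6S)-6-[2-(acetyloxy)ethyl]-6-methyl-1,2-dioxan-3-yl]propanoate | COC(=O)[C@H](C)[C@@H]1CC[C@@](C)(CCOC(C)=O)OO1
F5 | step 7 | (3S)-3-hydroperoxy-3-methylhept-6-en-1-ol | C=CCC[C@@](C)(CCO)OO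
F6 | step 7 | (3S)-3-[(2-methoxypropan-2-yl)peroxy]-3-methylhept-6-en-1-ol | C=CCC[C@@](C)(CCO)OOC(C)(C)OC
F7 | step 15 | methyl (2R)-2-[(3S,6R)-6-methyl-6-[(4S)-4-methyl-5-[(1-phenyl-1H-tetrazol-5-yl)sulfanyl]pentyl]-1,2-dioxan-3-yl]propanoate | COC(=O)[C@H](C)[C@@H]1CC[C@@](C)(CCC[C@H](C)CSc2nnnn2-c2ccccc2)OO1
F8 | step 15 | methyl (2R)-2-[(3S,6R)-6-methyl-6-[(4S)-4-methyl-5-[(1-phenyl-1H-tetrazol-5-yl)sulfonyl]pentyl]-1,2-dioxan-3-yl]propanoate | COC(=O)[C@H](C)[C@@H]1CC[C@@](C)(CCC[C@H](C)CS(=O)(=O)c2nnnn2-c2ccccc2)OO1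
F9 | step 15 | methyl (2R)-2-[(3S,6R)-6-[(4S,5E,8S)-8-[(2-methoxypropan-2-yl)peroxy]-4,8,12-trimethyltrideca-5,11-dien-1-yl]-6-methyl-1,2-dioxan-3-yl]propanoate | COC(=O)[C@H](C)[C@@H]1CC[C@@](C)(CCC[C@H](C)/C=C/C[C@](C)(CCC=C(C)C)OOC(C)(C)OC)OO1
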